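The runs were computed from invented constants; scatter was added.

**Vessel and zero.** The vessel is closed, stirred and isothermal, and free catalyst turns substrate into target with added ligand present. I take plain first order as the zero of my scale: percent curves then coincide at any charge, and one constant carries a flask.

the same everywhere: added ligand 2.3 mM
- elm: substrate 0.067 M; free catalyst 0.56 mM; run made earlier
- maple: substrate 0.15 M; free catalyst 0.56 mM; run made earlier
- alder: substrate 0.10 M; free catalyst 0.28 mM; run made earlier
- flask: substrate 0.10 M; free catalyst 0.56 mM; time 20 min

| run | time / min | target / % | substrate / % |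
|---|---|---|---|
| elm | 1.33 | 7 | 98 |
| elm | 3.00 | 9 | 88 |
| elm | 6.00 | 21 | 83 |
| elm | 15.0 | 40 | 64 |
| maple | 2.00 | 5 | 92 |
| maple | 6.00 | 18 | 85 |
| maple | 10.0 | 24 | 77 |
| maple | 15.0 | 36 | 66 |
| alder | 4.00 | 9 | 94 |
| alder | 8.00 | 14 | 92 |
| alder | 12.0 | 14 | 81 |
| alder | 15.0 | 22 | 84 |

(each reading ± 2 percentage points)

- target present at 20 min, in percent of the substrate charged
- substrate present at 20 min, in percent of the substrate charged

**Substrate charge.** By hand, a first-order loss leaves percentages untouched by the charge. At 15.0 min, elm shows 64% substrate and maple 66%, which agree within a scatter of 2 percentage points.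

**The constant.** In the readings of the runs, substrate and target sum near 100, so I average each substrate reading with 100 minus its target. From the last readings of elm and maple I get the pseudo-first-order constant k, the logarithm of charged over remaining substrate per unit time, 0.0303 min⁻¹.

**Free catalyst.** By hand, half the catalyst lowers the constant by the same factor. Alder reads 0.0140 min⁻¹, which is 0.462 of k.

**Ligand and time.** Added ligand is charged at 2.3 mM in elm, maple, alder and this flask, so its effect sits inside k. This flask shares the catalyst charge of elm and maple, so at 20 min I reckon exp(−kt) as 54.6% substrate and 45.4% target.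

**Forecast and flask.** The forecast, a little apart from my figures, says 43% target and 57% substrate, reasoning “so the reaction is about first order in substrate”. This flask gives 46.5% target and 53.5% substrate.

    substrate + free catalyst ⇌ catalyst intermediate A (K = 9.70 M⁻¹, k = 17.0 M⁻¹ s⁻¹)
    catalyst intermediate A → catalyst intermediate B (k = 29.0 s⁻¹)
    catalyst intermediate B → free catalyst + target (k = 0.410 s⁻¹)
    free catalyst + added ligand ⇌ idle complex, settled at all times (K = 7100 M⁻¹)

**Parked catalyst.** This flask's substrate reads back as k of 0.0313 min⁻¹, against my 0.0303 min⁻¹. At 20.0 min, idle complex holds 80.8% of the catalyst in this flask, and this parking, together with the early hour of the reading, keeps target at 46.5%; without the parking, or at ten times the time, target stands at 99.9%. Scaling k inversely with the charge of added ligand gives 0.0497 min⁻¹ for a neighbour flask, the same as this one but charged with 1.40 mM of added ligand, hence an estimate of 37.0% substrate at 20 min, and that neighbour stands at 36.7%.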